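**Retrosynthetic overview**

- The strategy rests on the C3=C4–C5=C6 diene of the ten-membered carbocycle (germacranolide numbering): ring-trans at C3=C4, ring-cis at C5=C6, lactone oxygen on C6 anti to C4. This is the footprint of an oxygen-outward conrotatory opening of a cyclobutene (C3–C4=C5–C6) cis-fused through the C3–C6 bond to an eight-membered carbocycle (C6, C7, C8, C9, C10, C1, C2, C3) that already carries the butenolide (C6, O, C12, C11, C7).
- Disconnections: the C3–C6 σ bond (retro-electrocyclisation); C6–C7 together with the lactone C12–O bond (alkenyl bromide onto a cyclobutenone carbonyl, Ni/Cr); the cyclobutenone from a C3=C4 ketene and ethoxyacetylene (C5, C6), with C15 from methyl addition and carbonyl transposition; C2–C3 by acetate aldol; C11–C13 by Stille coupling; C7–C8 by alkynylation of an aldehyde made from (R)-mevalonolactone.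
- Ring order: the four-membered ring first; then the eight-membered carbocycle and the butenolide in one operation; last the four- and eight-membered rings merge into the ten-membered ring. The four hydroxyls are then told apart by graded silyl ether lability.

Key step: step 16

**Remarks**

- Germacranolide locants (C1–C15) are used for all intermediates. The target is 2S,8R,10S with 3E and 5E alkenes.
- Assumption: the ketene/alkyne cycloaddition is not expected to control C3, so both C3 epimers are carried through steps 13–15 (one is drawn) and converge in step 16. The ligand and catalyst antipodes in steps 4 and 10 are taken to be those that deliver 8R and 2S, to be confirmed on the first run.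

**Route**

Step 1
Reactants: 1 (R)-mevalonolactone
Product: 2 (3R)-3,5-dihydroxy-N-methoxy-N,3-dimethylpentanamide
Conditions: MeNH(OMe)·HCl, i-PrMgCl, THF, −20 → 0 °C; aq. NH4Cl; crude product silylated at once
Reagents that add atoms: N,O-dimethylhydroxylamine hydrochloride, CNOC.Cl
Why: Aminolysis of the lactone by the chloromagnesium amide should give the open-chain N-methoxy-N-methylamide without touching the quaternary carbinol (future C10).

Step 2
Reactants: 2 diol amide
Product: 3 (3R)-N-methoxy-N,3-dimethyl-3,5-bis(triethylsilyloxy)pentanamide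
Conditions: TESOTf, 2,6-lutidine, CH2Cl2, −78 → 0 °C
Reagents that add atoms: triethylsilyl triflate, CC[Si](CC)(CC)OS(=O)(=O)C(F)(F)F
Why: The silyl triflate is reactive enough to silylate the tertiary as well as the primary hydroxyl, and it stops relactonisation.

Step 3
Reactants: 3 bis-silyl ether
Product: 5 C8 aldehyde with C10 OTES and the C2 N-methoxy-N-methylamide, via alkoxysulfonium chloride 4 (not isolated)
Conditions: (COCl)2, DMSO, CH2Cl2, −78 → −40 °C; then Et3N, −78 °C → rt
Reagents that add atoms: none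
Why: Under Swern conditions a primary triethylsilyl ether is cleaved by the chlorosulfonium salt and oxidised directly, while the hindered tertiary silyl ether should survive.

Step 4
Reactants: 5 aldehyde; 6 methyl propiolate
Product: 7 (8R) propargylic alcohol, methyl (4R,6R)-4-hydroxy-8-[methoxy(methyl)amino]-6-methyl-8-oxo-6-(triethylsilyloxy)oct-2-ynoate
Conditions: Me2Zn, ProPhenol ligand (20 mol%; antipode chosen for 8R), Ph3P=O (40 mol%), toluene, 0 → 4 °C
Reagents that add atoms: 6 methyl propiolate, C#CC(=O)OC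
Why: Catalytic asymmetric zinc alkynylation, in which the dinuclear zinc–ProPhenol complex delivers the alkynylzinc to one aldehyde face and so sets C8 under catalyst control.

Step 5
Reactants: 7 propargylic alcohol
Product: 8 C8 tert-butyldimethylsilyl ether of 7
Conditions: TBSOTf, 2,6-lutidine, CH2Cl2, −78 °C
Reagents that add atoms: tert-butyldimethylsilyl triflate, CC(C)(C)[Si](C)(C)OS(=O)(=O)C(F)(F)F
Why: Low-temperature silylation with a weak base protects the γ-hydroxy ynoate without base-induced isomerisation.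

Step 6
Reactants: 8 silylated ynoate
Product: 9 (E)-β-bromo-α-iodo enoate (Br on C7 cis to CO2Me, I on C11 cis to C8)
Conditions: IBr, CH2Cl2, −78 → 0 °C, dark
Reagents that add atoms: iodine monobromide, BrI
Why: Iodobromination of the ynoate should place iodine on the α-carbon C11 and bromide anti on the β-carbon C7, which fixes the geometry of the future C7=C11 alkene.

Step 7
Reactants: 9 bromo iodo enoate
Product: 10 (Z)-β-bromo-α-(hydroxymethyl) enoate (C13 hydroxymethyl cis to C8, Br cis to CO2Me)
Conditions: Bu3SnCH2OH, Pd(PPh3)4 (5 mol%), 1,4-dioxane, 80 °C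
Reagents that add atoms: (tributylstannyl)methanol, CCCC[Sn](CCCC)(CCCC)CO
Why: Stille coupling; zerovalent palladium should insert into the C–I bond faster than into the C–Br bond, and the hydroxymethyl group is transferred with retention of alkene geometry.

Step 8
Reactants: 10 allylic alcohol
Product: 11 C13 tert-butyldiphenylsilyl ether of 10
Conditions: TBDPSCl, imidazole, DMF, 0 °C → rt
Reagents that add atoms: tert-butyldiphenylsilyl chloride, CC(C)(C)[Si](Cl)(c1ccccc1)c1ccccc1
Why: Standard silylation of the primary allylic alcohol gives the most robust silyl ether of the set, to be removed last.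

Step 9
Reactants: 11 N-methoxy-N-methylamide
Product: 12 C2 aldehyde
Conditions: Cp2Zr(H)Cl, THF, rt
Reagents that add atoms: none
Why: Cp2Zr(H)Cl reduces tertiary amides to aldehydes through a stable zirconated hemiaminal and should leave the ester, the silyl ethers and the alkenyl bromide untouched.

Step 10
Reactants: 12 aldehyde; 13 tert-butyl[(1-methoxyvinyl)oxy]dimethylsilane
Product: 14 (2S) β-hydroxy methyl ester
Conditions: SiCl4, chiral binaphthyldiamine-derived bisphosphoramide (10 mol%; antipode chosen for 2S), i-Pr2NEt (10 mol%), CH2Cl2, −78 °C; aq. NaHCO3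
Reagents that add atoms: 13 tert-butyl[(1-methoxyvinyl)oxy]dimethylsilane, C=C(OC)O[Si](C)(C)C(C)(C)C
Why: Catalytic asymmetric Mukaiyama acetate aldol in which the phosphoramide-bound chlorosilyl cation is the chiral Lewis acid; C2 is set by the catalyst, since the quaternary C10 centre is expected to exert little 1,3-bias of its own.

Step 11
Reactants: 14 β-hydroxy ester
Product: 15 C2 triethylsilyl ether of 14
Conditions: TESCl, imidazole, DMF, 0 °C
Reagents that add atoms: chlorotriethylsilane, CC[Si](Cl)(CC)CC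
Why: Routine silylation of the secondary alcohol gives a group that can later be removed together with the C10 silyl ether.

Step 12
Reactants: 15 diester
Product: 16 β-silyloxy carboxylic acid (C4 acid; C12 methyl ester intact)
Conditions: Me3SnOH, ClCH2CH2Cl, 70 °C; dilute HCl wash
Reagents that add atoms: trimethyltin hydroxide, C[Sn](C)(C)O
Why: Me3SnOH hydrolyses unhindered methyl esters under nearly neutral conditions, so the shielded tetrasubstituted C12 enoate and the β-silyloxy group should be spared.

Step 13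
Reactants: 16 acid; 17 ethoxyacetylene
Product: 20 4-substituted 3-ethoxycyclobut-2-en-1-one (C4 carbonyl; both C3 epimers), via acid chloride 18 (not isolated), via ketene 19 (not isolated)
Conditions: 1-chloro-N,N,2-trimethylprop-1-en-1-amine, CH2Cl2, 0 °C → rt; then added over 4 h to 17 (5 equiv), Et3N, CH2Cl2, rt
Reagents that add atoms: 17 ethoxyacetylene, CCOC#C
Why: Neutral acid chloride formation, dehydrochlorination to the aldoketene and regioselective ketene–ynol ether [2+2] cycloaddition (ketene carbon C4 to the alkyne CH, C3 to the ethoxy-bearing carbon) should form the four-membered ring; C3 arises without control.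

Step 14
Reactants: 20 ethoxycyclobutenone
Product: 22 4-substituted 3-methylcyclobut-2-en-1-one (C6 ketone, C4 methyl), via tertiary cyclobutenol 21 (not isolated)
Conditions: MeLi, CeCl3, THF, −78 °C; aq. NH4Cl; then PPTS (cat.), wet THF, 0 °C
Reagents that add atoms: methyllithium, [Li]C; water, O
Why: The organocerium reagent should add 1,2 to the strained vinylogous-ester carbonyl rather than to the hindered enoate, and mild acid then hydrolyses the hydroxy enol ether with 1,3-transposition of the carbonyl to C6.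

Step 15
Reactants: 22 bromo enoate cyclobutenone
Product: 24 tricycle, cis-bicyclo[6.2.0]dec-9-ene fused to the butenolide, via bicyclic C6 carbinol ester 23 (not isolated)
Conditions: CrCl2 (10 equiv), NiCl2 (2 mol%), DMF/THF, syringe-pump addition to 0.002 M, rt → 40 °C
Reagents that add atoms: none
Why: Intramolecular Nozaki–Hiyama–Kishi reaction: the C7 alkenylchromium, formed with retention, should add 1,2 to the strained C6 ketone on the face that carries the C2 arm (the only approach an eight-membered tether allows, hence cis fusion), and the C6 alkoxide then lactonises onto the cis C12 ester.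

Step 16
Reactants: 24 tricycle
Product: 25 fully silylated ten-membered dienolide
Conditions: toluene (degassed, 0.005 M), 2,6-di-tert-butyl-4-methylphenol (cat.), 80–110 °C
Reagents that add atoms: none
Why: Heating should trigger a concerted conrotatory four-electron electrocyclic opening of the cyclobutene, in which the C3–C6 σ bond breaks while the C3=C4 and C5=C6 π bonds form; the closest known reaction type is the thermal opening of cis-bicyclo[6.2.0]dec-9-enes to cis,trans-cyclodeca-1,3-dienes. The ten-membered carbocycle is not closed by bond formation but arises by ring merger, because the breaking bond is the one shared by the four- and eight-membered rings, and the E-alkylidene butenolide appears in the same event. No stereocentre is created; C3 and C6 become trigonal, so both C3 epimers of 24 converge, and the two alkene geometries follow from the sense of conrotation. Because C2 and C7 lie on one face of the cyclobutene, one arm must turn inward and the other outward, so only a ring-cis/ring-trans diene is allowed, which an eight-membered partner can hold. The selectivity needed is between the two conrotatory senses, and it is secured by the outward preference of the acyloxy donor on C6 and of the C2 alkyl arm over hydrogen on C3, which both select the rotation giving O6 anti to C4 and C2 anti to C5. Strain release, the donor on C6 and the emerging cross-ring trienoate conjugation should bring the barrier into a range that the silyl ethers and the lactone tolerate.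

Step 17
Reactants: 25 silylated dienolide
Product: 26 C2,C10-diol (C8 OTBS and C13 OTBDPS retained)
Conditions: HF·pyridine, pyridine, THF, 0 °C → rt
Reagents that add atoms: none
Why: Buffered HF·pyridine cleaves triethylsilyl ethers much faster than the hindered secondary TBS ether and the TBDPS ether.

Step 18
Reactants: 26 diol
Product: 27 C2 acetate with free tertiary C10 hydroxyl
Conditions: Ac2O, pyridine, DMAP (cat.), CH2Cl2, 0 °C
Reagents that add atoms: acetic anhydride, CC(=O)OC(C)=O
Why: Under mild acylation conditions only the secondary allylic C2 hydroxyl should react; the tertiary C10 hydroxyl is too hindered.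

Step 19
Reactants: 27 acetate
Product: 28 C8 alcohol (C13 OTBDPS retained)
Conditions: aq. HF (48%), MeCN, 0 °C
Reagents that add atoms: none
Why: Under acidic fluoride conditions a secondary TBS ether is cleaved far faster than a primary TBDPS ether, and the acetate and the tertiary alcohol are not affected.

Step 20
Reactants: 28 C8 alcohol
Product: 29 C8 methacrylate, C13 silyl ether
Conditions: methacrylic anhydride, Et3N, DMAP (cat.), CH2Cl2, 0 °C → rt
Reagents that add atoms: methacrylic anhydride, C=C(C)C(=O)OC(=O)C(C)=C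
Why: DMAP-catalysed acylation of the only free secondary hydroxyl, again leaving the tertiary C10 hydroxyl free.

Step 21
Reactants: 29 silyl ether
Product: 30 target CNP0246543.2
Conditions: TBAF, AcOH (1:1), THF, 0 °C → rt
Reagents that add atoms: none
Why: Acetic-acid-buffered fluoride removes the primary TBDPS ether while suppressing acyl migration and conjugate addition to the dienolide.

**Compound list**

1 | (R)-mevalonolactone | C1C[C@@](C)(O)CC(=O)O1 | starting material
2 | (3R)-3,5-dihydroxy-N-methoxy-N,3-dimethylpentanamide | OCC[C@@](C)(O)CC(=O)N(C)OC | intermediate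
3 | (3R)-N-methoxy-N,3-dimethyl-3,5-bis(triethylsilyloxy)pentanamide | CC[Si](CC)(CC)OCC[C@@](C)(O[Si](CC)(CC)CC)CC(=O)N(C)OC | intermediate
4 | dimethyl(alkoxy)sulfonium chloride at the primary C8 oxygen (not isolated) | C[S+](C)OCC[C@@](C)(O[Si](CC)(CC)CC)CC(=O)N(C)OC.[Cl-] | intermediate
5 | C8 aldehyde, (3R)-N-methoxy-N,3-dimethyl-5-oxo-3-(triethylsilyloxy)pentanamide | O=CC[C@@](C)(O[Si](CC)(CC)CC)CC(=O)N(C)OC | intermediate
6 | methyl propiolate | C#CC(=O)OC | starting material
7 | (8R) propargylic alcohol, methyl (4R,6R)-4-hydroxy-8-[methoxy(methyl)amino]-6-methyl-8-oxo-6-(triethylsilyloxy)oct-2-ynoate | O[C@@H](C#CC(=O)OC)C[C@@](C)(O[Si](CC)(CC)CC)CC(=O)N(C)OC | intermediate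
8 | C8 tert-butyldimethylsilyl ether of 7 | CC(C)(C)[Si](C)(C)O[C@@H](C#CC(=O)OC)C[C@@](C)(O[Si](CC)(CC)CC)CC(=O)N(C)OC | intermediate
9 | (E)-β-bromo-α-iodo enoate (Br at C7 cis to CO2Me, I at C11) | CC(C)(C)[Si](C)(C)O[C@@H](/C(Br)=C(/C(=O)OC)I)C[C@@](C)(O[Si](CC)(CC)CC)CC(=O)N(C)OC | intermediate
10 | (Z)-β-bromo-α-(hydroxymethyl) enoate | CC(C)(C)[Si](C)(C)O[C@@H](/C(Br)=C(/C(=O)OC)CO)C[C@@](C)(O[Si](CC)(CC)CC)CC(=O)N(C)OC | intermediate
11 | C13 tert-butyldiphenylsilyl ether of 10 | CC(C)(C)[Si](C)(C)O[C@@H](/C(Br)=C(/C(=O)OC)CO[Si](c1ccccc1)(c1ccccc1)C(C)(C)C)C[C@@](C)(O[Si](CC)(CC)CC)CC(=O)N(C)OC | intermediate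
12 | C2 aldehyde | CC(C)(C)[Si](C)(C)O[C@@H](/C(Br)=C(/C(=O)OC)CO[Si](c1ccccc1)(c1ccccc1)C(C)(C)C)C[C@@](C)(O[Si](CC)(CC)CC)CC=O | intermediate
13 | tert-butyl[(1-methoxyvinyl)oxy]dimethylsilane | C=C(OC)O[Si](C)(C)C(C)(C)C | starting material
14 | (2S) β-hydroxy methyl ester | CC(C)(C)[Si](C)(C)O[C@@H](/C(Br)=C(/C(=O)OC)CO[Si](c1ccccc1)(c1ccccc1)C(C)(C)C)C[C@@](C)(O[Si](CC)(CC)CC)C[C@H](O)CC(=O)OC | intermediate
15 | C2 triethylsilyl ether of 14 | CC(C)(C)[Si](C)(C)O[C@@H](/C(Br)=C(/C(=O)OC)CO[Si](c1ccccc1)(c1ccccc1)C(C)(C)C)C[C@@](C)(O[Si](CC)(CC)CC)C[C@H](O[Si](CC)(CC)CC)CC(=O)OC | intermediate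
16 | β-silyloxy carboxylic acid | CC(C)(C)[Si](C)(C)O[C@@H](/C(Br)=C(/C(=O)OC)CO[Si](c1ccccc1)(c1ccccc1)C(C)(C)C)C[C@@](C)(O[Si](CC)(CC)CC)C[C@H](O[Si](CC)(CC)CC)CC(=O)O | intermediate
17 | ethoxyacetylene | CCOC#C | starting material
18 | acid chloride of 16 (not isolated) | CC(C)(C)[Si](C)(C)O[C@@H](/C(Br)=C(/C(=O)OC)CO[Si](c1ccccc1)(c1ccccc1)C(C)(C)C)C[C@@](C)(O[Si](CC)(CC)CC)C[C@H](O[Si](CC)(CC)CC)CC(=O)Cl | intermediate
19 | monosubstituted ketene, C3=C4=O (not isolated) | CC(C)(C)[Si](C)(C)O[C@@H](/C(Br)=C(/C(=O)OC)CO[Si](c1ccccc1)(c1ccccc1)C(C)(C)C)C[C@@](C)(O[Si](CC)(CC)CC)C[C@H](O[Si](CC)(CC)CC)C=C=O | intermediate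
20 | 4-substituted 3-ethoxycyclobut-2-en-1-one (one C3 epimer drawn, both carried) | CC(C)(C)[Si](C)(C)O[C@@H](/C(Br)=C(/C(=O)OC)CO[Si](c1ccccc1)(c1ccccc1)C(C)(C)C)C[C@@](C)(O[Si](CC)(CC)CC)C[C@H](O[Si](CC)(CC)CC)[C@@H]1C(=O)C=C1OCC | intermediate
21 | tertiary 1-methylcyclobutenol from methyl addition at C4 (not isolated) | CC(C)(C)[Si](C)(C)O[C@@H](/C(Br)=C(/C(=O)OC)CO[Si](c1ccccc1)(c1ccccc1)C(C)(C)C)C[C@@](C)(O[Si](CC)(CC)CC)C[C@H](O[Si](CC)(CC)CC)[C@@H]1C(C)(O)C=C1OCC | intermediate
22 | 4-substituted 3-methylcyclobut-2-en-1-one, C6 ketone (one C3 epimer drawn) | CC(C)(C)[Si](C)(C)O[C@@H](/C(Br)=C(/C(=O)OC)CO[Si](c1ccccc1)(c1ccccc1)C(C)(C)C)C[C@@](C)(O[Si](CC)(CC)CC)C[C@H](O[Si](CC)(CC)CC)[C@@H]1C(C)=CC1=O | intermediate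
23 | bicyclic C6 tertiary carbinol with cis C12 methyl ester, present as its chromium alkoxide (not isolated) | CC(C)(C)[Si](C)(C)O[C@@H]1C[C@@](C)(O[Si](CC)(CC)CC)C[C@H](O[Si](CC)(CC)CC)[C@@H]2C(C)=C[C@]2(O)/C1=C(\C(=O)OC)CO[Si](c1ccccc1)(c1ccccc1)C(C)(C)C | intermediate
24 | tricycle: cis-bicyclo[6.2.0]dec-9-ene fused at C6–C7 to the butenolide (H-3 and O-6 on one face) | CC(C)(C)[Si](C)(C)O[C@@H]1C[C@@](C)(O[Si](CC)(CC)CC)C[C@H](O[Si](CC)(CC)CC)[C@@H]2C(C)=C[C@@]23OC(=O)C(CO[Si](c4ccccc4)(c4ccccc4)C(C)(C)C)=C13 | intermediate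
25 | silylated ten-membered (3E,5E)-dienolide | CC(C)(C)[Si](C)(C)O[C@@H]1C[C@@](C)(O[Si](CC)(CC)CC)C[C@H](O[Si](CC)(CC)CC)/C=C(C)/C=C2/OC(=O)C(CO[Si](c3ccccc3)(c3ccccc3)C(C)(C)C)=C21 | intermediate
26 | C2,C10-diol | CC(C)(C)[Si](C)(C)O[C@@H]1C[C@@](C)(O)C[C@H](O)/C=C(C)/C=C2/OC(=O)C(CO[Si](c3ccccc3)(c3ccccc3)C(C)(C)C)=C21 | intermediate
27 | C2 acetate | CC(C)(C)[Si](C)(C)O[C@@H]1C[C@@](C)(O)C[C@H](OC(C)=O)/C=C(C)/C=C2/OC(=O)C(CO[Si](c3ccccc3)(c3ccccc3)C(C)(C)C)=C21 | intermediate
28 | C8 alcohol | O[C@@H]1C[C@@](C)(O)C[C@H](OC(C)=O)/C=C(C)/C=C2/OC(=O)C(CO[Si](c3ccccc3)(c3ccccc3)C(C)(C)C)=C21 | intermediate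
29 | C8 methacrylate, C13 tert-butyldiphenylsilyl ether | C=C(C)C(=O)O[C@@H]1C[C@@](C)(O)C[C@H](OC(C)=O)/C=C(C)/C=C2/OC(=O)C(CO[Si](c3ccccc3)(c3ccccc3)C(C)(C)C)=C21 | intermediate
30 | CNP0246543.2, (2S,8R,10S)-2-acetoxy-10,13-dihydroxy-8-methacryloyloxygermacra-3E,5E,7(11)-trien-12,6-olide | C=C(C)C(=O)O[C@@H]1C[C@@](C)(O)C[C@H](OC(C)=O)/C=C(C)/C=C2/OC(=O)C(CO)=C21 | target

**Step count**

Total: 21 steps. Longest linear sequence: 21 steps, from 1.

**Steps most likely to fail, with fallbacks**

Step 15. Carbonyl addition of the hindered alkenylchromium to a ketone through an eight-membered transition state may be slower than protodebromination and reduction of the cyclobutenone by CrCl2. The fallback reverses the order of ring opening and ring closure; it sets out from 22 and returns at 25. Heating 22 with MeNH(OMe) in toluene (80–100 °C) would open the cyclobutenone to the vinylketene with the C2 arm outward and trap it as the (3E)-β,γ-unsaturated N-methoxy-N-methyl amide F1. Cp2Zr(H)Cl would reduce it to the β,γ-unsaturated aldehyde F2. Nozaki–Hiyama–Kishi macrocyclisation onto this aldehyde (CrCl2, NiCl2 cat., DMSO/THF, high dilution), a far better acceptor than the ketone, would form C6–C7 and the ten-membered ring at once, with lactonisation to the ten-membered γ-H butenolide F3 (its C6 epimers are of no consequence). Soft enolisation (TBSOTf, Et3N) would give the 2-silyloxyfuran F4, NBS at −78 °C the γ-bromobutenolide F5, and Et3N would eliminate HBr across C5–C6 to give 25. The ring, with its trans C3=C4 alkene, should accept the new alkene only as ring-cis.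

Step 16. The oxygen-inward sense of conrotation may compete, or the dienolide may isomerise or decompose at the temperature the opening needs. The fallback turns the C6 donor into an alkoxide; it sets out from 24 and returns at 25. KOSiMe3 (THF, 0 °C → rt) would open the lactone, and the cyclobutenyl alkoxide should undergo oxyanion-accelerated conrotatory opening at or below room temperature with oxygen outward. Kinetic protonation of the dienolate at C5 would give the ten-membered (3E) keto acid F6, which after mild acidification should exist as its ring tautomer, the hydroxybutenolide F7. Dehydration (MsCl, Et3N, CH2Cl2, 0 °C) would restore the C5=C6 alkene, ring-cis by ring constraint, and give 25.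

Step 13. Dimerisation of the aldoketene, or β-elimination of the C2 silyloxy group during dehydrochlorination, may outrun the cycloaddition. The fallback replaces the ketene by a keteniminium salt and ethoxyacetylene by propyne, which also makes step 14 unnecessary; it sets out from 16 and returns at 22. Coupling of 16 with Me2NH (EDC·HCl, HOBt, CH2Cl2) would give the N,N-dimethylamide F8. Tf2O and 2,4,6-collidine (ClCH2CH2Cl) would convert it into the keteniminium triflate F9, which does not dimerise. F9 should add [2+2] to propyne (sealed vessel, rt → 60 °C), the alkyne CH bonding to the iminium carbon, to give the cyclobuteniminium triflate F10, and aqueous NaHCO3 would hydrolyse this to 22. In this variant the former carboxyl carbon becomes C6 and propyne supplies C4, C5 and C15.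

**Further compounds**

F1 | step 15 | (3E)-β,γ-unsaturated N-methoxy-N-methyl amide from vinylketene trapping | CC(C)(C)[Si](C)(C)O[C@@H](/C(Br)=C(/C(=O)OC)CO[Si](c1ccccc1)(c1ccccc1)C(C)(C)C)C[C@@](C)(O[Si](CC)(CC)CC)C[C@H](O[Si](CC)(CC)CC)/C=C(C)/CC(=O)N(C)OC
F2 | step 15 | (3E)-β,γ-unsaturated C6 aldehyde | CC(C)(C)[Si](C)(C)O[C@@H](/C(Br)=C(/C(=O)OC)CO[Si](c1ccccc1)(c1ccccc1)C(C)(C)C)C[C@@](C)(O[Si](CC)(CC)CC)C[C@H](O[Si](CC)(CC)CC)/C=C(C)/CC=O
F3 | step 15 | ten-membered γ-H butenolide (C6 epimers) | CC(C)(C)[Si](C)(C)O[C@@H]1C[C@@](C)(O[Si](CC)(CC)CC)C[C@H](O[Si](CC)(CC)CC)/C=C(C)/CC2OC(=O)C(CO[Si](c3ccccc3)(c3ccccc3)C(C)(C)C)=C21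
F4 | step 15 | ring-fused 2-(tert-butyldimethylsilyloxy)furan | CC(C)(C)[Si](C)(C)O[C@@H]1C[C@@](C)(O[Si](CC)(CC)CC)C[C@H](O[Si](CC)(CC)CC)/C=C(C)/Cc2oc(O[Si](C)(C)C(C)(C)C)c(CO[Si](c3ccccc3)(c3ccccc3)C(C)(C)C)c21
F5 | step 15 | γ-bromobutenolide (Br on C6) | CC(C)(C)[Si](C)(C)O[C@@H]1C[C@@](C)(O[Si](CC)(CC)CC)C[C@H](O[Si](CC)(CC)CC)/C=C(C)/CC2(Br)OC(=O)C(CO[Si](c3ccccc3)(c3ccccc3)C(C)(C)C)=C21
F6 | step 16 | ten-membered (3E) C6 keto acid | CC(C)(C)[Si](C)(C)O[C@@H]1C[C@@](C)(O[Si](CC)(CC)CC)C[C@H](O[Si](CC)(CC)CC)/C=C(C)/CC(=O)/C1=C(\C(=O)O)CO[Si](c1ccccc1)(c1ccccc1)C(C)(C)C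
F7 | step 16 | hydroxybutenolide ring tautomer of F6 (OH on C6) | CC(C)(C)[Si](C)(C)O[C@@H]1C[C@@](C)(O[Si](CC)(CC)CC)C[C@H](O[Si](CC)(CC)CC)/C=C(C)/CC2(O)OC(=O)C(CO[Si](c3ccccc3)(c3ccccc3)C(C)(C)C)=C21
F8 | step 13 | N,N-dimethylamide of 16 | CC(C)(C)[Si](C)(C)O[C@@H](/C(Br)=C(/C(=O)OC)CO[Si](c1ccccc1)(c1ccccc1)C(C)(C)C)C[C@@](C)(O[Si](CC)(CC)CC)C[C@H](O[Si](CC)(CC)CC)CC(=O)N(C)C
F9 | step 13 | keteniminium triflate | CC(C)(C)[Si](C)(C)O[C@@H](/C(Br)=C(/C(=O)OC)CO[Si](c1ccccc1)(c1ccccc1)C(C)(C)C)C[C@@](C)(O[Si](CC)(CC)CC)C[C@H](O[Si](CC)(CC)CC)C=C=[N+](C)C.[O-]S(=O)(=O)C(F)(F)F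
F10 | step 13 | 4-substituted 3-methylcyclobut-2-en-1-iminium triflate (C3 epimers) | CC(C)(C)[Si](C)(C)O[C@@H](/C(Br)=C(/C(=O)OC)CO[Si](c1ccccc1)(c1ccccc1)C(C)(C)C)C[C@@](C)(O[Si](CC)(CC)CC)C[C@H](O[Si](CC)(CC)CC)C1C(C)=CC1=[N+](C)C.[O-]S(=O)(=O)C(F)(F)F
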